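The readings come from a simulation for an exercise; the scatter is artificial.

Saturday's flask held half the substrate of Thursday's flask, the flask asked about, so the same share of the charge is a smaller amount on Saturday.

all flasks: coupling partner 0.737 M
- Thursday's: substrate 0.67 M; the very flask that is asked about, followed so far
- Saturday's: substrate 0.34 M; run made earlier
- flask: substrate 0.67 M; time 8.0 min

| run | time / min | target / % | crystals / % |
|---|---|---|---|
| Thursday's | 0.200 | 1.1 | 0.1 |
| Thursday's | 0.667 | 0.2 | 0 |
| Thursday's | 1.00 | 0 | 0 |
| Thursday's | 1.50 | 1.0 | 0 |
| Thursday's | 2.50 | 2.7 | 0.5 |
| Saturday's | 1.00 | 0.7 | 0.9 |
| Saturday's | 2.50 | 1.9 | 0.1 |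
| Saturday's | 3.00 | 2.3 | 0.2 |
| Saturday's | 5.00 | 3.8 | 0.6 |
| Saturday's | 6.00 | 4.3 | 0 |

(readings scatter by 0.5 percentage points)

- amounts and yields of target count crystals too
- given per volume of solution although it is solid: crystals
- what was read earlier has a scatter of 0.5 percentage points, one standard deviation
- steps under discussion: substrate -> intermediate; crystals <-> target; coupling partner + intermediate -> target; substrate <-> dormant form; target -> over-reaction product

* the target and crystals together standing at 8.0 min, as a percentage of the substrate charged
* concentration of target in solution at 8.0 min, in percent of saturation

**Does the share of the charge depend on the charge?** At 2.50 min, target reads 2.7% in Thursday's flask and 1.9% in Saturday's. The gap of 0.8 percentage points is not far beyond a scatter of 0.5 points on each reading, so I take the share as roughly independent of the charge.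

**Your figure for the yield?** A straight line from zero through Saturday's last reading reaches 5.73% at 8.0 min, and I commit to that.

**What do the crystals tell you?** At 6.00 min, Saturday's flask reads 4.3% target and 0% crystals, so I take that amount as dissolved. Call it the clear fraction 2.18%: the amount of target seen dissolved without crystals, divided by a flask's own charge, here Thursday's.

**So is that saturation?** No, it is a reading of a floor under the solubility. My yield stands above it, and there the readings are silent, so I give no figure for saturation.

**And the forecast?** It gives 6.5%, above my figure, and 95% of saturation, while writing that “solubility is only bounded from below”.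

The flask gives 4.41% and 4.76% of saturation, with crystals at 0% at 8.00 min.

    substrate → intermediate (k = 0.00350 s⁻¹)
    crystals ⇌ target, rate k2*(cs2 - [target]) while solid is left; crystals form when [target] > cs2 (solubility = 0.620 M, k = 0.780 s⁻¹)
    coupling partner + intermediate → target (k = 0.00190 M⁻¹ s⁻¹)
    substrate ⇌ dormant form (K = 0.970, k = 0.00160 s⁻¹)
    target → over-reaction product (k = 0.0120 s⁻¹)

Read back from these two numbers, saturation lies at 92.6% of this flask's charge, far above the clear fraction, and the yield stands at twice that fraction. In a neighbouring flask with 0.27 M of substrate, the other charges and the time held, the clear fraction becomes 5.41%. Its target and crystals together stand below that fraction, at 4.80%, and its crystals at 0%.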